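The flavone is cut at both bonds to C4: C4a–C4 on ring A and C4–C3, the methoxy-bearing carbon of the future pyranone ring C. Because C4 is a ketone carbon lying between an electron-rich aryl carbon and an enolisable α-methoxy carbon, it can be supplied as CO: a palladium-catalysed carbonylative α-arylation joins a ring-A aryl iodide, CO and a ring-B methoxymethyl ketone to the open 2-methoxy-1,3-diketone in one operation. The iodide carries iodine at C4a, the C8 prenyl group, MOM ethers on O5 and O7 and a silyl ether only on the future O1, so ring C later closes through that oxygen alone.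

Key step: step 11

Remark on stereochemistry: the target has no stereocentre and is achiral, so there is no enantiomer to select. The stereocentres that appear in 12, 15, 16 and 17 form racemic and are erased before the target.

Remark on design: iodine is placed on ring A while the phenol is still free and before any prenyl group exists, because electrophilic iodine would cyclise an o-prenylphenol onto its alkene. The iodine then also blocks one ortho position in the Claisen step. Ring B is taken from a bromocatechol aldehyde, so the two catechol hydroxyls never have to be told apart.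

Abbreviations: MOM = methoxymethyl; TBS = tert-butyldimethylsilyl; prenyl = 3-methylbut-2-en-1-yl.

**Route**

Step 1
Reactants: 1 phloroglucinol
Product: 2 3,5-bis(methoxymethoxy)phenol
Conditions: MOMCl (2.0 equiv), i-Pr2NEt (2.2 equiv), DMF, 0 °C to rt; chromatographic separation from mono- and tris-ethers
Reagents that add atoms: chloromethyl methyl ether (MOMCl), COCCl
Why: Williamson-type acetal etherification of a C3-symmetric triol is statistical but gives a single bis-ether constitution, and the mono-ether can be resubmitted.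

Step 2
Reactants: 2 3,5-bis(methoxymethoxy)phenol
Product: 3 2-iodo-3,5-bis(methoxymethoxy)phenol
Conditions: I2 (1.0 equiv), NaHCO3, THF/H2O, 0 °C
Reagents that add atoms: iodine, II
Why: electrophilic aromatic iodination of the phenol/phenoxide should go ortho to the free hydroxyl (two equivalent, less crowded sites) rather than between the two MOM ethers, and the bicarbonate buffer keeps the acetals intact.

Step 3
Reactants: 3 2-iodo-3,5-bis(methoxymethoxy)phenol; 4 3-chloro-3-methylbut-1-yne
Product: 5 2-iodo-1,5-bis(methoxymethoxy)-3-[(2-methylbut-3-yn-2-yl)oxy]benzene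
Conditions: DBU, CuCl2·2H2O (cat.), MeCN, 0 °C
Reagents that add atoms: none
Why: copper-catalysed propargylic O-alkylation of a phenol with a tertiary propargylic chloride proceeds through a copper acetylide/allenylidene, so no SN2 at the tertiary carbon is needed, and at 0 °C the aryl iodide is not engaged.

Step 4
Reactants: 5 2-iodo-1,5-bis(methoxymethoxy)-3-[(2-methylbut-3-yn-2-yl)oxy]benzene
Product: 6 2-iodo-1,5-bis(methoxymethoxy)-3-[(2-methylbut-3-en-2-yl)oxy]benzene
Conditions: H2 (1 atm), Lindlar catalyst, quinoline, EtOAc, rt, stopped after one equivalent of H2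
Reagents that add atoms: none
Why: Lindlar semi-hydrogenation reduces the terminal alkyne on the lead- and quinoline-poisoned surface much faster than it cleaves the aryl C–I bond or saturates the resulting vinyl group.

Step 5
Reactants: 6 2-iodo-1,5-bis(methoxymethoxy)-3-[(2-methylbut-3-en-2-yl)oxy]benzene
Product: 7 2-iodo-3,5-bis(methoxymethoxy)-6-prenylphenol
Conditions: N,N-diethylaniline, 120 °C
Reagents that add atoms: none
Why: aromatic Claisen rearrangement ([3,3]) of the 1,1-dimethylallyl ether, accelerated by the gem-dimethyl group, delivers the inverted (linear) prenyl group to the only free ortho carbon because iodine blocks the other, and the freed hydroxyl marks the oxygen that will become O1.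

Step 6
Reactants: 7 2-iodo-3,5-bis(methoxymethoxy)-6-prenylphenol
Product: 8 tert-butyl[2-iodo-3,5-bis(methoxymethoxy)-6-prenylphenoxy]dimethylsilane
Conditions: TBSCl, imidazole, DMAP (cat.), DMF, rt to 40 °C
Reagents that add atoms: tert-butyldimethylsilyl chloride, CC(C)(C)[Si](C)(C)Cl
Why: imidazole-promoted O-silylation of the single free phenol gives a fluoride-labile ether orthogonal to the acid-labile MOM groups, and chloride conditions avoid silyl triflate attack on the acetals.

Step 7
Reactants: 9 3-bromo-4,5-dihydroxybenzaldehyde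
Product: 10 3-bromo-4,5-bis(methoxymethoxy)benzaldehyde
Conditions: MOMCl (2.5 equiv), i-Pr2NEt, CH2Cl2, 0 °C to rt
Reagents that add atoms: chloromethyl methyl ether (MOMCl), COCCl
Why: exhaustive Williamson-type MOM etherification protects both catechol hydroxyls at once, so no regiochemical question arises.

Step 8
Reactants: 10 3-bromo-4,5-bis(methoxymethoxy)benzaldehyde
Product: 11 3,4-bis(methoxymethoxy)-5-prenylbenzaldehyde
Conditions: tributyl(prenyl)stannane (1.2 equiv), Pd(PPh3)4 (5 mol %), DMF, 95 °C
Reagents that add atoms: tributyl(3-methylbut-2-en-1-yl)stannane, CCCC[Sn](CCCC)(CCCC)CC=C(C)C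
Why: Stille cross-coupling of the electron-poor aryl bromide with the prenylstannane should form the aryl–CH2 bond at the unhindered allyl terminus to give the linear prenyl arene, and it tolerates the aldehyde and the MOM acetals.

Step 9
Reactants: 11 3,4-bis(methoxymethoxy)-5-prenylbenzaldehyde
Product: 12 1-[3,4-bis(methoxymethoxy)-5-prenylphenyl]-2-methoxyethan-1-ol (racemic)
Conditions: Bu3SnCH2OMe, n-BuLi, THF, −78 °C; then 11, −78 °C; H2O
Reagents that add atoms: tributyl(methoxymethyl)stannane, COC[Sn](CCCC)(CCCC)CCCC (delivered as methoxymethyllithium, [Li]COC)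
Why: tin–lithium exchange gives methoxymethyllithium, whose 1,2-addition to the aldehyde installs the CH2OMe carbon (the future C3); the new carbinol centre forms racemic by unselective addition and is erased in step 10.

Step 10
Reactants: 12 1-[3,4-bis(methoxymethoxy)-5-prenylphenyl]-2-methoxyethan-1-ol
Product: 13 1-[3,4-bis(methoxymethoxy)-5-prenylphenyl]-2-methoxyethan-1-one
Conditions: Dess–Martin periodinane, NaHCO3, CH2Cl2, 0 °C to rt
Reagents that add atoms: none
Why: Dess–Martin oxidation of the benzylic secondary alcohol gives the aryl methoxymethyl ketone under buffered, near-neutral conditions that leave the prenyl alkene and MOM acetals untouched.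

Step 11
Reactants: 8 tert-butyl[2-iodo-3,5-bis(methoxymethoxy)-6-prenylphenoxy]dimethylsilane; 14 carbon monoxide; 13 1-[3,4-bis(methoxymethoxy)-5-prenylphenyl]-2-methoxyethan-1-one
Product: 15 1-[2-(tert-butyldimethylsilyloxy)-4,6-bis(methoxymethoxy)-3-prenylphenyl]-3-[3,4-bis(methoxymethoxy)-5-prenylphenyl]-2-methoxypropane-1,3-dione (racemic, enolisable)
Conditions: 13 (2.0 equiv), NaHMDS (2.0 equiv), 1,4-dioxane, rt; then 8, Pd(dba)2 (5 mol %), Xantphos (6 mol %), CO (1 atm), 80 °C; aq. NH4Cl
Reagents that add atoms: none
Why: Oxidative addition of Pd(0)/Xantphos to the C4a–I bond of 8 is followed by migratory insertion of CO (14) to an aroylpalladium(II) complex; the sodium enolate of 13 then replaces iodide on palladium, bonds through its α-carbon, and reductive elimination creates C4–C3, so C4a–C4 and C4–C3 are made together and C4 with its oxygen originates from CO. The closest known reaction type is the palladium-catalysed carbonylative α-arylation of aryl ketones with aryl iodides to 1,3-diketones. No ring closes in this step, and the only new stereocentre, the enolisable C3 methine, forms as a racemate without control and becomes sp2 in step 12. The step needs CO insertion to outrun direct α-arylation and C-acylation to outrun O-acylation: the two ortho oxygen substituents crowd the arylpalladium and favour the less congested aroyl complex, the wide bite angle of Xantphos speeds acyl–carbon reductive elimination, and the methoxy-chelated sodium enolate reacts at carbon. The second equivalent of enolate deprotonates the acidic diketone as it forms, which protects it from retro-Claisen cleavage and further coupling, and because the base is fully consumed in pre-enolisation no free amide can intercept the aroylpalladium. The hindered TBS ether, the MOM acetals and the prenyl alkenes should be inert to these non-nucleophilic conditions, and surplus 13 should be recoverable.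

Step 12
Reactants: 15 1-[2-(tert-butyldimethylsilyloxy)-4,6-bis(methoxymethoxy)-3-prenylphenyl]-3-[3,4-bis(methoxymethoxy)-5-prenylphenyl]-2-methoxypropane-1,3-dione
Product: 18 2-[3,4-bis(methoxymethoxy)-5-prenylphenyl]-3-methoxy-5,7-bis(methoxymethoxy)-8-prenyl-4H-chromen-4-one, via free phenol diketone 16 (not isolated), via cyclic hemiketal 17 (not isolated)
Conditions: TBAF, AcOH, THF, 0 °C; extractive work-up; then CSA (10 mol %), 4 Å MS, CH2Cl2, rt
Reagents that add atoms: none
Why: buffered fluoride desilylation frees only the phenol next to the prenyl group, which adds to the ring-B ketone, and acid-catalysed cyclodehydration of the o-hydroxyaryl 1,3-diketone (the closing stage of a Baker–Venkataraman flavone synthesis) forms O1–C2 and C2=C3 and erases the transient stereocentres, while the MOM ether on O5 rules out the 6-prenyl isomer.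

Step 13
Reactants: 18 2-[3,4-bis(methoxymethoxy)-5-prenylphenyl]-3-methoxy-5,7-bis(methoxymethoxy)-8-prenyl-4H-chromen-4-one
Product: 19 5,7,3',4'-tetrahydroxy-3-methoxy-8,5'-diprenylflavone
Conditions: 3 M aq. HCl/MeOH (1:5), 45 °C, Ar, monitored and stopped at full conversion
Reagents that add atoms: none
Why: acid-catalysed acetal methanolysis removes the four aryl MOM groups as dimethoxymethane under conditions commonly used for prenylated flavonoids, and the C3 methyl ether is stable to them.

**Compound list**

1 | phloroglucinol | Oc1cc(O)cc(O)c1 | starting material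
2 | 3,5-bis(methoxymethoxy)phenol | COCOc1cc(O)cc(OCOC)c1 | intermediate
3 | 2-iodo-3,5-bis(methoxymethoxy)phenol | COCOc1cc(O)c(I)c(OCOC)c1 | intermediate
4 | 3-chloro-3-methylbut-1-yne | C#CC(C)(C)Cl | starting material
5 | 2-iodo-1,5-bis(methoxymethoxy)-3-[(2-methylbut-3-yn-2-yl)oxy]benzene | C#CC(C)(C)Oc1cc(OCOC)cc(OCOC)c1I | intermediate
6 | 2-iodo-1,5-bis(methoxymethoxy)-3-[(2-methylbut-3-en-2-yl)oxy]benzene | C=CC(C)(C)Oc1cc(OCOC)cc(OCOC)c1I | intermediate
7 | 2-iodo-3,5-bis(methoxymethoxy)-6-(3-methylbut-2-en-1-yl)phenol | CC(C)=CCc1c(O)c(I)c(OCOC)cc1OCOC | intermediate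
8 | tert-butyl[2-iodo-3,5-bis(methoxymethoxy)-6-(3-methylbut-2-en-1-yl)phenoxy]dimethylsilane | CC(C)(C)[Si](C)(C)Oc1c(CC=C(C)C)c(OCOC)cc(OCOC)c1I | intermediate
9 | 3-bromo-4,5-dihydroxybenzaldehyde | O=Cc1cc(O)c(O)c(Br)c1 | starting material
10 | 3-bromo-4,5-bis(methoxymethoxy)benzaldehyde | COCOc1cc(C=O)cc(Br)c1OCOC | intermediate
11 | 3,4-bis(methoxymethoxy)-5-(3-methylbut-2-en-1-yl)benzaldehyde | COCOc1cc(C=O)cc(CC=C(C)C)c1OCOC | intermediate
12 | 1-[3,4-bis(methoxymethoxy)-5-(3-methylbut-2-en-1-yl)phenyl]-2-methoxyethan-1-ol (racemic) | COCC(O)c1cc(OCOC)c(OCOC)c(CC=C(C)C)c1 | intermediate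
13 | 1-[3,4-bis(methoxymethoxy)-5-(3-methylbut-2-en-1-yl)phenyl]-2-methoxyethan-1-one | COCC(=O)c1cc(OCOC)c(OCOC)c(CC=C(C)C)c1 | intermediate
14 | carbon monoxide | [C-]#[O+] | starting material
15 | 1-[2-(tert-butyldimethylsilyloxy)-4,6-bis(methoxymethoxy)-3-(3-methylbut-2-en-1-yl)phenyl]-3-[3,4-bis(methoxymethoxy)-5-(3-methylbut-2-en-1-yl)phenyl]-2-methoxypropane-1,3-dione (racemic) | CC(C)(C)[Si](C)(C)Oc1c(CC=C(C)C)c(OCOC)cc(OCOC)c1C(=O)C(OC)C(=O)c1cc(OCOC)c(OCOC)c(CC=C(C)C)c1 | intermediate
16 | 1-[2-hydroxy-4,6-bis(methoxymethoxy)-3-(3-methylbut-2-en-1-yl)phenyl]-3-[3,4-bis(methoxymethoxy)-5-(3-methylbut-2-en-1-yl)phenyl]-2-methoxypropane-1,3-dione (racemic, not isolated) | Oc1c(CC=C(C)C)c(OCOC)cc(OCOC)c1C(=O)C(OC)C(=O)c1cc(OCOC)c(OCOC)c(CC=C(C)C)c1 | intermediate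
17 | 2-[3,4-bis(methoxymethoxy)-5-(3-methylbut-2-en-1-yl)phenyl]-2-hydroxy-3-methoxy-5,7-bis(methoxymethoxy)-8-(3-methylbut-2-en-1-yl)chroman-4-one (racemic diastereomer mixture, not isolated) | COC1C(=O)c2c(OCOC)cc(OCOC)c(CC=C(C)C)c2OC1(O)c1cc(OCOC)c(OCOC)c(CC=C(C)C)c1 | intermediate
18 | 2-[3,4-bis(methoxymethoxy)-5-(3-methylbut-2-en-1-yl)phenyl]-3-methoxy-5,7-bis(methoxymethoxy)-8-(3-methylbut-2-en-1-yl)-4H-chromen-4-one | COc1c(-c2cc(OCOC)c(OCOC)c(CC=C(C)C)c2)oc2c(CC=C(C)C)c(OCOC)cc(OCOC)c2c1=O | intermediate
19 | 5,7,3',4'-tetrahydroxy-3-methoxy-8,5'-diprenylflavone | COc1c(-c2cc(O)c(O)c(CC=C(C)C)c2)oc2c(CC=C(C)C)c(O)cc(O)c2c1=O | target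

**Totals and risks**

Total step count: 13. Longest linear sequence: 9 steps (steps 1–6, then 11–13); the ring-B branch (steps 7–10) is 4 steps.

Steps most likely to fail:

1. Step 11. What may go wrong: coupling without CO uptake (direct α-arylation), acylation of the enolate on oxygen, or sluggish oxidative addition at the hindered, electron-rich C–I bond under CO. The fallback builds the same diketone by stepwise polar chemistry with C4 taken from DMF. It sets out from 8 and 13 and comes back at 15. Iodine–magnesium exchange on 8 (i-PrMgCl·LiCl, THF, −40 °C) should give [2-(tert-butyldimethylsilyloxy)-4,6-bis(methoxymethoxy)-3-prenylphenyl]magnesium chloride F1, which is formylated with DMF to 2-(tert-butyldimethylsilyloxy)-4,6-bis(methoxymethoxy)-3-prenylbenzaldehyde F2. The lithium enolate of 13 (LDA, THF, −78 °C) is then added to F2 in an aldol reaction to give 3-[2-(tert-butyldimethylsilyloxy)-4,6-bis(methoxymethoxy)-3-prenylphenyl]-1-[3,4-bis(methoxymethoxy)-5-prenylphenyl]-3-hydroxy-2-methoxypropan-1-one F3 as a diastereomer mixture. Dess–Martin oxidation of its carbinol returns the route to 15.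

2. Step 2. What may go wrong: iodination at the carbon between the two MOM ethers (para to the hydroxyl) or a second iodination. The fallback replaces electrophilic substitution by directed ortho-metalation. It sets out from 2 and comes back at 3. Carbamoylation of 2 (ClCONEt2, K2CO3, MeCN, reflux) gives 3,5-bis(methoxymethoxy)phenyl N,N-diethylcarbamate F4. Lithiation with s-BuLi/TMEDA in THF at −78 °C, directed by the carbamate to the carbon between it and a MOM ether, gives the 2-lithio-3,5-bis(methoxymethoxy)phenyl N,N-diethylcarbamate F5, and an iodine quench gives 2-iodo-3,5-bis(methoxymethoxy)phenyl N,N-diethylcarbamate F6. Basic hydrolysis (NaOH, EtOH/H2O, reflux) then returns 3.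

3. Step 13. What may go wrong: acid-induced cyclisation of the two o-prenylphenol units to 2,2-dimethylchromans, or addition of HCl or methanol across the prenyl alkenes, before all four acetals are cleaved. The fallback avoids protic acid by exchanging the acetals for silyl ethers. It sets out from 18 and comes back at 19. Treatment of 18 with TMSOTf and 2,2'-bipyridyl in MeCN (0 °C to rt) should convert the aryl MOM ethers into 2-[3,4-bis(trimethylsilyloxy)-5-prenylphenyl]-3-methoxy-8-prenyl-5,7-bis(trimethylsilyloxy)-4H-chromen-4-one F7, and the aqueous work-up hydrolyses the four TMS ethers to give 19.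

**Further compounds**

F1 | step 11 | [2-(tert-butyldimethylsilyloxy)-4,6-bis(methoxymethoxy)-3-(3-methylbut-2-en-1-yl)phenyl]magnesium chloride | CC(C)(C)[Si](C)(C)Oc1c(CC=C(C)C)c(OCOC)cc(OCOC)c1[Mg]Cl
F2 | step 11 | 2-(tert-butyldimethylsilyloxy)-4,6-bis(methoxymethoxy)-3-(3-methylbut-2-en-1-yl)benzaldehyde | CC(C)(C)[Si](C)(C)Oc1c(CC=C(C)C)c(OCOC)cc(OCOC)c1C=O
F3 | step 11 | 3-[2-(tert-butyldimethylsilyloxy)-4,6-bis(methoxymethoxy)-3-(3-methylbut-2-en-1-yl)phenyl]-1-[3,4-bis(methoxymethoxy)-5-(3-methylbut-2-en-1-yl)phenyl]-3-hydroxy-2-methoxypropan-1-one (diastereomer mixture, racemic) | CC(C)(C)[Si](C)(C)Oc1c(CC=C(C)C)c(OCOC)cc(OCOC)c1C(O)C(OC)C(=O)c1cc(OCOC)c(OCOC)c(CC=C(C)C)c1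
F4 | step 2 | 3,5-bis(methoxymethoxy)phenyl N,N-diethylcarbamate | CCN(CC)C(=O)Oc1cc(OCOC)cc(OCOC)c1
F5 | step 2 | 2-lithio-3,5-bis(methoxymethoxy)phenyl N,N-diethylcarbamate | CCN(CC)C(=O)Oc1cc(OCOC)cc(OCOC)c1[Li]
F6 | step 2 | 2-iodo-3,5-bis(methoxymethoxy)phenyl N,N-diethylcarbamate | CCN(CC)C(=O)Oc1cc(OCOC)cc(OCOC)c1I
F7 | step 13 | 2-[3,4-bis(trimethylsilyloxy)-5-(3-methylbut-2-en-1-yl)phenyl]-3-methoxy-8-(3-methylbut-2-en-1-yl)-5,7-bis(trimethylsilyloxy)-4H-chromen-4-one | COc1c(-c2cc(O[Si](C)(C)C)c(O[Si](C)(C)C)c(CC=C(C)C)c2)oc2c(CC=C(C)C)c(O[Si](C)(C)C)cc(O[Si](C)(C)C)c2c1=O
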